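**Plan**

- Retrosynthesis (ring C numbered C1 = carbon bearing the ring B ether, C2 = CH, C3–C5 = hydroxylated carbons, C6 = carbon bearing the ring D ether): with the hydroxyls masked as methyl ethers, the cuts are the ring C C5–C6 bond (Claisen), the C1–O bond to ring B (oxa-Michael), C3–C4 (aldol), C2–C3 (alkyne formylation), the C6–O bond to ring D (propargylation), and the two outer diaryl ether bonds A–B and D–E.
- Forward: rings A/B and D/E are joined on benzaldehydes, and each aldehyde is turned into a phenol. The D–E phenol is grown into a six-carbon ynone keto ester, the A–B phenol adds to it, and ring C is folded from this chain last and aromatises.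
- Enabling feature: ring C has five contiguous oxygenated carbons; its C1, C3 and C5 oxygens are 1,3,5-related and map onto an enol-ether-masked 3,5-dioxo ester, so the two bulky aryloxy groups on adjacent C1 and C6 can be installed on the open chain.
- Stereochemistry: the target has no stereocenter. The chain stereocenters are formed without control and erased by oxidation and aromatisation; the E enol ether geometry is the thermodynamic one and is re-equilibrated during ring closure.

Key step: step 10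

**Remarks on the chemistry**

- Chain locants (ester carbon = chain C1 … aryloxymethyl carbon = chain C6) map onto ring C as chain C1→C5, C2→C4, C3→C3, C4→C2, C5→C1, C6→C6.
- Compounds 2 and 7 are assumed to be commercial.
- Compound 18 is a mixture of racemic diastereomers; 19 and 20 are racemic at chain C2.
- Compound 20 is drawn as the E isomer; any Z isomer should converge in step 10.

**Route**

Step 1
Reactants: 1 2,4,6-trimethoxyphenol; 2 4-bromo-2,6-dimethoxybenzaldehyde
Product: 3 2,6-dimethoxy-4-(2,4,6-trimethoxyphenoxy)benzaldehyde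
Conditions: CuI (10 mol %), picolinic acid (20 mol %), K3PO4, DMSO, 90 °C
Reagents that add atoms: none
Why: Ullmann-type copper-catalysed diaryl ether synthesis, in which the picolinic acid ligand system is the one established for di-ortho-substituted phenols and the para-formyl group activates the bromide.

Step 2
Reactants: 3 2,6-dimethoxy-4-(2,4,6-trimethoxyphenoxy)benzaldehyde
Product: 5 2,6-dimethoxy-4-(2,4,6-trimethoxyphenoxy)phenol, via aryl formate 4 (not isolated)
Conditions: 30% aq. H2O2, H2SO4 (cat.), MeOH, 0 °C → rt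
Reagents that add atoms: hydrogen peroxide, OO
Why: Acid-catalysed Dakin (Baeyer–Villiger-type) oxidation, in which the electron-rich 2,6-dimethoxyaryl group migrates to oxygen and formate 4 is methanolysed in the same pot, as in the standard preparation of polymethoxyphenols from their benzaldehydes.

Step 3
Reactants: 6 3-hydroxy-4,5-dimethoxybenzaldehyde; 7 3,4,5-trimethoxyphenylboronic acid
Product: 8 3,4-dimethoxy-5-(3,4,5-trimethoxyphenoxy)benzaldehyde
Conditions: Cu(OAc)2 (20 mol %), pyridine, 4 Å molecular sieves, O2 (1 atm), CH2Cl2, rt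
Reagents that add atoms: none
Why: Chan–Lam oxidative O-arylation of a phenol with an unhindered arylboronic acid, which proceeds at room temperature and tolerates the aldehyde.

Step 4
Reactants: 8 3,4-dimethoxy-5-(3,4,5-trimethoxyphenoxy)benzaldehyde
Product: 10 3,4-dimethoxy-5-(3,4,5-trimethoxyphenoxy)phenol, via aryl formate 9 (not isolated)
Conditions: 30% aq. H2O2, H2SO4 (cat.), MeOH, 0 °C → rt
Reagents that add atoms: hydrogen peroxide, OO
Why: Acid-catalysed Dakin oxidation, in which the para-methoxy group makes the aryl group the migrating one and the formate is cleaved by methanol in situ.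

Step 5
Reactants: 10 3,4-dimethoxy-5-(3,4,5-trimethoxyphenoxy)phenol; 11 propargyl bromide
Product: 12 1,2-dimethoxy-5-(prop-2-yn-1-yloxy)-3-(3,4,5-trimethoxyphenoxy)benzene
Conditions: K2CO3, acetone, reflux
Reagents that add atoms: none
Why: Williamson ether synthesis (SN2 of the phenoxide on a primary propargylic bromide), which forms the future ring C C6–O bond at an sp3 carbon instead of by aryl–oxygen coupling.

Step 6
Reactants: 12 1,2-dimethoxy-5-(prop-2-yn-1-yloxy)-3-(3,4,5-trimethoxyphenoxy)benzene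
Product: 15 4-[3,4-dimethoxy-5-(3,4,5-trimethoxyphenoxy)phenoxy]but-2-ynal, via lithium acetylide 13 (not isolated), via lithium hemiaminal alkoxide 14 (not isolated)
Conditions: n-BuLi, THF, −78 °C; DMF, −78 → 0 °C; reverse quench into cold 10% aq. KH2PO4
Reagents that add atoms: N,N-dimethylformamide, CN(C)C=O
Why: Formylation of a lithium acetylide with DMF, in which the terminal alkyne C–H is removed much faster than any aryl C–H at −78 °C and the buffered reverse quench keeps the liberated dimethylamine from adding to the ynal.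

Step 7
Reactants: 15 4-[3,4-dimethoxy-5-(3,4,5-trimethoxyphenoxy)phenoxy]but-2-ynal; 16 methyl methoxyacetate
Product: 18 methyl 6-[3,4-dimethoxy-5-(3,4,5-trimethoxyphenoxy)phenoxy]-3-hydroxy-2-methoxyhex-4-ynoate, via lithium enolate 17 (not isolated)
Conditions: LiN(iPr)2, THF, −78 °C (16 → 17); then 15, −78 °C; aq. NH4Cl
Reagents that add atoms: none
Why: Aldol addition of an ester lithium enolate to the aldehyde carbonyl (1,2-addition is expected at −78 °C); the two new stereocenters at chain C2 and C3 are formed without control and need none, since C3 is oxidised in step 8 and C2 becomes an aromatic carbon in step 10.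

Step 8
Reactants: 18 methyl 6-[3,4-dimethoxy-5-(3,4,5-trimethoxyphenoxy)phenoxy]-3-hydroxy-2-methoxyhex-4-ynoate
Product: 19 methyl 6-[3,4-dimethoxy-5-(3,4,5-trimethoxyphenoxy)phenoxy]-2-methoxy-3-oxohex-4-ynoate
Conditions: Dess–Martin periodinane (1.2 equiv), CH2Cl2, 0 °C → rt
Reagents that add atoms: none
Why: Dess–Martin oxidation of a propargylic alcohol to the ynone under neutral, non-basic conditions that leave the sensitive ynone keto ester intact, with the reagent limited to avoid oxidation at chain C2.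

Step 9
Reactants: 19 methyl 6-[3,4-dimethoxy-5-(3,4,5-trimethoxyphenoxy)phenoxy]-2-methoxy-3-oxohex-4-ynoate; 5 2,6-dimethoxy-4-(2,4,6-trimethoxyphenoxy)phenol
Product: 20 methyl (E)-5-[2,6-dimethoxy-4-(2,4,6-trimethoxyphenoxy)phenoxy]-6-[3,4-dimethoxy-5-(3,4,5-trimethoxyphenoxy)phenoxy]-2-methoxy-3-oxohex-4-enoate
Conditions: DABCO (20 mol %), MeCN, 0 °C → rt
Reagents that add atoms: none
Why: Amine-catalysed oxa-Michael addition of the phenol to the ynone, in which oxygen can only add at chain C5, so the hindered ring B–O–ring C ether is made without aryl–oxygen coupling and the β-aryloxy enone should settle as the E isomer (CH2 cis to the ketone), the usual thermodynamic geometry of β-alkoxy enones.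

Step 10
Reactants: 20 methyl (E)-5-[2,6-dimethoxy-4-(2,4,6-trimethoxyphenoxy)phenoxy]-6-[3,4-dimethoxy-5-(3,4,5-trimethoxyphenoxy)phenoxy]-2-methoxy-3-oxohex-4-enoate
Product: 24 4-[3,4-dimethoxy-5-(3,4,5-trimethoxyphenoxy)phenoxy]-5-[2,6-dimethoxy-4-(2,4,6-trimethoxyphenoxy)phenoxy]-2-methoxybenzene-1,3-diol, via potassium C2 enolate 21 (not isolated), via potassium C6 dienolate 22 (not isolated), via cyclohexenedione 23 (not isolated)
Conditions: KOtBu (3 equiv), THF/t-BuOH 4:1, degassed, argon, 0 → 50 °C; then 1 M HCl, 0 °C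
Reagents that add atoms: none
Why: KOtBu first removes the most acidic proton, chain C2–H between ketone and ester, giving enolate 21 in which the ester is switched off; because t-BuOH keeps all proton transfers reversible, 21 should stay in equilibrium with a small amount of the chain C6 dienolate 22 (C6–H is γ to the ketone through the C4=C5 enol ether and α to the ring D aryloxy group), and only 22 can close the ring. Its C6 terminus attacks the ester carbonyl (chain C1), methoxide leaves, and cyclohexenedione 23 enolises twice to the aromatic resorcinol dianion, which makes the sequence irreversible and draws the enolate equilibria forward. The closest known reaction type is the alkoxide-mediated intramolecular Claisen (Dieckmann-type) cyclisation that proceeds in the presence of a more acidic malonate or keto ester proton, as in Michael–Claisen routes to cyclohexane-1,3-diones and resorcinols and in base-mediated closures of enol-ether-masked 3,5-dioxo esters. Ring C closes in a 6-(enolendo)-exo-trig mode, which needs chain C2 and C5 cis on the C3=C4 enolate bond and C6 cis to C3; the latter is the E geometry of 20, and both are re-established by reversible dienolate formation. No stereocenter is created, and the chain C2 stereocenter of 20 is destroyed on aromatisation. The step needs carbon–carbon closure to outrun loss of the ring B aryloxide from chain C5: the aryl enol ether cannot lactonise to a 2-pyranone as a free 5-oxo group would, tert-butoxide is too bulky to exchange the vinylogous aryl ester, the enolate form shields the enone from nucleophiles, and the enolate oxygen has no ring of workable size to acylate.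

Step 11
Reactants: 24 4-[3,4-dimethoxy-5-(3,4,5-trimethoxyphenoxy)phenoxy]-5-[2,6-dimethoxy-4-(2,4,6-trimethoxyphenoxy)phenoxy]-2-methoxybenzene-1,3-diol
Product: 25 4-[3,4-dihydroxy-5-(3,4,5-trihydroxyphenoxy)phenoxy]-5-[2,6-dihydroxy-4-(2,4,6-trihydroxyphenoxy)phenoxy]benzene-1,2,3-triol
Conditions: BBr3 (25 equiv), CH2Cl2, −78 °C → rt, argon; then degassed H2O, 0 °C
Reagents that add atoms: none
Why: Lewis-acid-mediated cleavage of aryl methyl ethers (boron coordinates the ether oxygen and bromide attacks the methyl group by SN2), which removes all eleven methyl groups while the diaryl ether bonds, lacking an sp3 carbon on oxygen, are not cleaved.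

**Compound list**

1 | 2,4,6-trimethoxyphenol | COc1cc(OC)c(O)c(OC)c1 | starting material
2 | 4-bromo-2,6-dimethoxybenzaldehyde | COc1cc(Br)cc(OC)c1C=O | starting material
3 | 2,6-dimethoxy-4-(2,4,6-trimethoxyphenoxy)benzaldehyde | COc1cc(Oc2c(OC)cc(OC)cc2OC)cc(OC)c1C=O | intermediate
4 | 2,6-dimethoxy-4-(2,4,6-trimethoxyphenoxy)phenyl formate | O=COc1c(OC)cc(Oc2c(OC)cc(OC)cc2OC)cc1OC | intermediate
5 | 2,6-dimethoxy-4-(2,4,6-trimethoxyphenoxy)phenol | Oc1c(OC)cc(Oc2c(OC)cc(OC)cc2OC)cc1OC | intermediate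
6 | 3-hydroxy-4,5-dimethoxybenzaldehyde | COc1cc(C=O)cc(O)c1OC | starting material
7 | 3,4,5-trimethoxyphenylboronic acid | COc1cc(B(O)O)cc(OC)c1OC | starting material
8 | 3,4-dimethoxy-5-(3,4,5-trimethoxyphenoxy)benzaldehyde | COc1cc(C=O)cc(Oc2cc(OC)c(OC)c(OC)c2)c1OC | intermediate
9 | 3,4-dimethoxy-5-(3,4,5-trimethoxyphenoxy)phenyl formate | O=COc1cc(OC)c(OC)c(Oc2cc(OC)c(OC)c(OC)c2)c1 | intermediate
10 | 3,4-dimethoxy-5-(3,4,5-trimethoxyphenoxy)phenol | Oc1cc(OC)c(OC)c(Oc2cc(OC)c(OC)c(OC)c2)c1 | intermediate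
11 | propargyl bromide | C#CCBr | starting material
12 | 1,2-dimethoxy-5-(prop-2-yn-1-yloxy)-3-(3,4,5-trimethoxyphenoxy)benzene | C#CCOc1cc(OC)c(OC)c(Oc2cc(OC)c(OC)c(OC)c2)c1 | intermediate
13 | lithium acetylide of 12 | [Li+].[C-]#CCOc1cc(OC)c(OC)c(Oc2cc(OC)c(OC)c(OC)c2)c1 | intermediate
14 | lithium 1-(dimethylamino)-4-[3,4-dimethoxy-5-(3,4,5-trimethoxyphenoxy)phenoxy]but-2-yn-1-olate | [Li+].[O-]C(N(C)C)C#CCOc1cc(OC)c(OC)c(Oc2cc(OC)c(OC)c(OC)c2)c1 | intermediate
15 | 4-[3,4-dimethoxy-5-(3,4,5-trimethoxyphenoxy)phenoxy]but-2-ynal | O=CC#CCOc1cc(OC)c(OC)c(Oc2cc(OC)c(OC)c(OC)c2)c1 | intermediate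
16 | methyl methoxyacetate | COCC(=O)OC | starting material
17 | lithium enolate of methyl methoxyacetate | [Li+].[O-]C(OC)=COC | intermediate
18 | methyl 6-[3,4-dimethoxy-5-(3,4,5-trimethoxyphenoxy)phenoxy]-3-hydroxy-2-methoxyhex-4-ynoate (mixture of racemic diastereomers) | COC(=O)C(OC)C(O)C#CCOc1cc(OC)c(OC)c(Oc2cc(OC)c(OC)c(OC)c2)c1 | intermediate
19 | methyl 6-[3,4-dimethoxy-5-(3,4,5-trimethoxyphenoxy)phenoxy]-2-methoxy-3-oxohex-4-ynoate (racemic) | COC(=O)C(OC)C(=O)C#CCOc1cc(OC)c(OC)c(Oc2cc(OC)c(OC)c(OC)c2)c1 | intermediate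
20 | methyl (E)-5-[2,6-dimethoxy-4-(2,4,6-trimethoxyphenoxy)phenoxy]-6-[3,4-dimethoxy-5-(3,4,5-trimethoxyphenoxy)phenoxy]-2-methoxy-3-oxohex-4-enoate (racemic at C2) | COC(=O)C(OC)C(=O)/C=C(/Oc1c(OC)cc(Oc2c(OC)cc(OC)cc2OC)cc1OC)COc1cc(OC)c(OC)c(Oc2cc(OC)c(OC)c(OC)c2)c1 | intermediate
21 | potassium C2 enolate of 20 | [K+].COC(=O)C(OC)=C([O-])/C=C(/Oc1c(OC)cc(Oc2c(OC)cc(OC)cc2OC)cc1OC)COc1cc(OC)c(OC)c(Oc2cc(OC)c(OC)c(OC)c2)c1 | intermediate
22 | potassium C6 dienolate of 20 (chain C2 and C5 cis on C3=C4; C5=C6 geometry open) | [K+].COC(=O)C(OC)/C([O-])=C\C(Oc1c(OC)cc(Oc2c(OC)cc(OC)cc2OC)cc1OC)=COc1cc(OC)c(OC)c(Oc2cc(OC)c(OC)c(OC)c2)c1 | intermediate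
23 | 5-[2,6-dimethoxy-4-(2,4,6-trimethoxyphenoxy)phenoxy]-6-[3,4-dimethoxy-5-(3,4,5-trimethoxyphenoxy)phenoxy]-2-methoxycyclohex-4-ene-1,3-dione (stereoisomer mixture) | COC1C(=O)C=C(Oc2c(OC)cc(Oc3c(OC)cc(OC)cc3OC)cc2OC)C(Oc2cc(OC)c(OC)c(Oc3cc(OC)c(OC)c(OC)c3)c2)C1=O | intermediate
24 | 4-[3,4-dimethoxy-5-(3,4,5-trimethoxyphenoxy)phenoxy]-5-[2,6-dimethoxy-4-(2,4,6-trimethoxyphenoxy)phenoxy]-2-methoxybenzene-1,3-diol | Oc1cc(Oc2c(OC)cc(Oc3c(OC)cc(OC)cc3OC)cc2OC)c(Oc2cc(OC)c(OC)c(Oc3cc(OC)c(OC)c(OC)c3)c2)c(O)c1OC | intermediate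
25 | 4-[3,4-dihydroxy-5-(3,4,5-trihydroxyphenoxy)phenoxy]-5-[2,6-dihydroxy-4-(2,4,6-trihydroxyphenoxy)phenoxy]benzene-1,2,3-triol | Oc1cc(O)c(Oc2cc(O)c(Oc3cc(O)c(O)c(O)c3Oc3cc(O)c(O)c(Oc4cc(O)c(O)c(O)c4)c3)c(O)c2)c(O)c1 | target

**Step count**

Total: 11 steps. Longest linear sequence: 9 steps (steps 3–11, from 6 and 7 to 25); steps 1–2 form the two-step branch to phenol 5.

**Steps most likely to fail, with fallbacks**

Step 10. The substrate may rest as its chain C2 enolate for so long that ring closure no longer competes with slow expulsion of the ring B aryloxide from chain C5 (vinylogous acyl cleavage, or O-cyclisation to a 4-pyranone). The fallback removes the C2 proton by raising chain C2 to the ketal level and sets out from alkyne 12. Its lithium acetylide 13 (n-BuLi, THF, −78 °C) would be added to an excess of dimethyl 2,2-dimethoxymalonate to give methyl 6-[3,4-dimethoxy-5-(3,4,5-trimethoxyphenoxy)phenoxy]-2,2-dimethoxy-3-oxohex-4-ynoate F1. DABCO-catalysed addition of phenol 5, as in step 9, should then give methyl (E)-5-[2,6-dimethoxy-4-(2,4,6-trimethoxyphenoxy)phenoxy]-6-[3,4-dimethoxy-5-(3,4,5-trimethoxyphenoxy)phenoxy]-2,2-dimethoxy-3-oxohex-4-enoate F2. With no competing acidic site, KOtBu in THF deprotonates chain C6 only, and the same C6-to-C1 Claisen closure should give 5-hydroxy-6,6-dimethoxy-3-[2,6-dimethoxy-4-(2,4,6-trimethoxyphenoxy)phenoxy]-4-[3,4-dimethoxy-5-(3,4,5-trimethoxyphenoxy)phenoxy]cyclohexa-2,4-dien-1-one F3, an ortho-quinone monoketal held as its vinylogous acid anion until the quench. Without purification, F3 would be reduced with Zn in AcOH; reductive loss of one ketal methoxy group aromatises the ring and brings the route back at 24.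

Step 9. Self-reaction of the enolised ynone keto ester (intramolecular O-addition to the triple bond, or carbon addition between molecules) may outpace conjugate addition of the hindered phenoxide. The fallback changes the order of events so that no ynone keto ester is ever formed, and sets out from ynal 15. Phenol 5 would be added to 15 (DABCO cat., CH2Cl2, 0 °C) to give (E)-3-[2,6-dimethoxy-4-(2,4,6-trimethoxyphenoxy)phenoxy]-4-[3,4-dimethoxy-5-(3,4,5-trimethoxyphenoxy)phenoxy]but-2-enal F4. Aldol addition of lithium enolate 17 (THF, −78 °C) should give methyl (E)-5-[2,6-dimethoxy-4-(2,4,6-trimethoxyphenoxy)phenoxy]-6-[3,4-dimethoxy-5-(3,4,5-trimethoxyphenoxy)phenoxy]-3-hydroxy-2-methoxyhex-4-enoate F5. Dess–Martin oxidation of this allylic alcohol returns the route at 20.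

Step 11. Cleavage of the eleven ethers may stop at partly methylated stages, and the electron-rich polyphenol may oxidise in air during aqueous isolation and chromatography. The fallback isolates the product as a stable derivative and sets out from 24. After the BBr3 treatment and a methanol quench, the volatiles would be removed under argon and the crude material acetylated (Ac2O, pyridine, DMAP cat.) to 4-[3,4-diacetoxy-5-(3,4,5-triacetoxyphenoxy)phenoxy]-5-[2,6-diacetoxy-4-(2,4,6-triacetoxyphenoxy)phenoxy]benzene-1,2,3-triyl triacetate F6. F6 can be chromatographed and separated from under-demethylated material, which can be resubmitted. Acid-catalysed methanolysis (HCl generated from AcCl in degassed MeOH, rt) followed by evaporation should release 25 without base or air exposure.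

**Further compounds**

F1 | step 10 | methyl 6-[3,4-dimethoxy-5-(3,4,5-trimethoxyphenoxy)phenoxy]-2,2-dimethoxy-3-oxohex-4-ynoate | COC(=O)C(OC)(OC)C(=O)C#CCOc1cc(OC)c(OC)c(Oc2cc(OC)c(OC)c(OC)c2)c1
F2 | step 10 | methyl (E)-5-[2,6-dimethoxy-4-(2,4,6-trimethoxyphenoxy)phenoxy]-6-[3,4-dimethoxy-5-(3,4,5-trimethoxyphenoxy)phenoxy]-2,2-dimethoxy-3-oxohex-4-enoate | COC(=O)C(OC)(OC)C(=O)/C=C(/Oc1c(OC)cc(Oc2c(OC)cc(OC)cc2OC)cc1OC)COc1cc(OC)c(OC)c(Oc2cc(OC)c(OC)c(OC)c2)c1
F3 | step 10 | 5-hydroxy-6,6-dimethoxy-3-[2,6-dimethoxy-4-(2,4,6-trimethoxyphenoxy)phenoxy]-4-[3,4-dimethoxy-5-(3,4,5-trimethoxyphenoxy)phenoxy]cyclohexa-2,4-dien-1-one | COC1(OC)C(=O)C=C(Oc2c(OC)cc(Oc3c(OC)cc(OC)cc3OC)cc2OC)C(Oc2cc(OC)c(OC)c(Oc3cc(OC)c(OC)c(OC)c3)c2)=C1O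
F4 | step 9 | (E)-3-[2,6-dimethoxy-4-(2,4,6-trimethoxyphenoxy)phenoxy]-4-[3,4-dimethoxy-5-(3,4,5-trimethoxyphenoxy)phenoxy]but-2-enal | O=C/C=C(/Oc1c(OC)cc(Oc2c(OC)cc(OC)cc2OC)cc1OC)COc1cc(OC)c(OC)c(Oc2cc(OC)c(OC)c(OC)c2)c1
F5 | step 9 | methyl (E)-5-[2,6-dimethoxy-4-(2,4,6-trimethoxyphenoxy)phenoxy]-6-[3,4-dimethoxy-5-(3,4,5-trimethoxyphenoxy)phenoxy]-3-hydroxy-2-methoxyhex-4-enoate (mixture of racemic diastereomers) | COC(=O)C(OC)C(O)/C=C(/Oc1c(OC)cc(Oc2c(OC)cc(OC)cc2OC)cc1OC)COc1cc(OC)c(OC)c(Oc2cc(OC)c(OC)c(OC)c2)c1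
F6 | step 11 | 4-[3,4-diacetoxy-5-(3,4,5-triacetoxyphenoxy)phenoxy]-5-[2,6-diacetoxy-4-(2,4,6-triacetoxyphenoxy)phenoxy]benzene-1,2,3-triyl triacetate | CC(=O)Oc1cc(OC(C)=O)c(Oc2cc(OC(C)=O)c(Oc3cc(OC(C)=O)c(OC(C)=O)c(OC(C)=O)c3Oc3cc(OC(C)=O)c(OC(C)=O)c(Oc4cc(OC(C)=O)c(OC(C)=O)c(OC(C)=O)c4)c3)c(OC(C)=O)c2)c(OC(C)=O)c1
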